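## Structural features

The target is a flavone. Benzene ring A is fused through C4a–C8a to the 4-pyranone ring C (O1, C2, C3, C4), phenyl ring B sits on C2, and C7 carries a methoxy group. C8 carries C3', the alpha-carbon of a 5,5-dimethylfuran-2(5H)-one (ring D: O1', C2'=O, C3', C4'H, C5'Me2); these atom labels are kept for all precursors. There is no stereocentre and no open-chain double bond, so the problem is one of connectivity and crowding only. C8 lies between two oxygen-bearing carbons (C7–OMe and C8a–O1), so the C8–C3' bond joins a di-ortho-substituted arene carbon to a fully substituted alkene carbon, and ring D must twist out of the plane of ring A. C5' is a fully substituted carbon bound to oxygen and blocks enolisation of ring D, so the weak points are reversible lactone opening, conjugate addition at C4', and attack of hard nucleophiles at C2 of ring C. The real difficulty is the hindered C8–C3' bond together with ring D built on it. The key step exploits the six-atom path O1–C8a–C8–C3'–C4'–C5': the oxygen on C8a is ortho to C8 and C5' must carry an oxygen in any case, so C5' can first be hung on that phenol oxygen as a propargyl ether, the chain can be passed to C8 by a [3,3] shift, and C5' can then be handed over to the carboxyl oxygen O1'.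

## Logic of the disconnections

**11 to 10.** The O1–C2 bond of ring C is cut and two hydrogens are returned (to O1 and C3). Ring C is the nucleophile-sensitive ring, and removing it frees the oxygen on C8a, which the key step needs. The gain is one ring. The demand is an oxidative closure that leaves ring D and the electron-rich ring A untouched.

**10 to 8 + 9.** The C2=C3 bond is cut (aldol retron). Ring B and C2 come from 9, and 8 keeps the whole crowded region in a small benzene derivative. The demand is that the acetyl methyl group be the only carbon acid. This holds because C5' is quaternary and C4'–H is vinylic.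

**8 to 5 (key disconnection).**
- Two bonds are cut, C8–C3' and O1'–C5', and a bond absent from the target is drawn instead, from C5' to the oxygen on C8a. 8 and 5 are isomers.
- In one sentence: 8 arises from 5 by an isomerisation in which an aromatic propargyl Claisen shift moves the six-carbon chain from the phenol oxygen to the flanked ring carbon, and the carboxyl group then takes C5' over from that oxygen to close ring D.
- The gain is large. The hindered bond and ring D disappear together, and what is left is an aryl ether with a linear chain.
- The tether runs through the oxygen on C8a, not the one on C7, for three reasons. Its second ortho position is blocked by the acyl carbon, so C8 is the only productive site. The freed phenol ends up hydrogen-bonded to that acyl group, which gives the oxygen-to-oxygen transfer a driving force. The freed phenol is also exactly what ring C needs later.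
- A tether through the C7 oxygen of a finished ring system would save a step on paper, but it would leave C6 open and offer no driving force.
- The demand on the forward step is that lactone formation win over the pyran that such ethers normally give.

**5 to 3 + 4.** The C2'–C3' bond is cut. C2' comes from the C1 electrophile 4, and 3 is a plain terminal alkyne. The demand is a carboxylation that works without a strong base, since the acetyl group is more acidic than the alkyne C–H.

**3 to 1 + 2.** The bond from the C8a oxygen to C5' is cut. 1 already holds the methoxy group, the acyl carbon and the phenol in the right pattern, and 2 brings C3', C4', C5' and both methyl groups. The demand is formation of a tertiary C–O bond on a hydrogen-bonded phenol, which calls for the copper allenylidene pathway rather than direct substitution.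

## Other disconnections considered

**Alternative 1:** This is the first that comes to mind. The cut is C8–C3' between two finished halves. The forward key step is a Stille (or Suzuki–Miyaura) coupling of 8-iodo-7-methoxy-2-phenyl-4H-chromen-4-one A1 with 5,5-dimethyl-3-(tributylstannyl)furan-2(5H)-one A2 under zerovalent palladium. Grounds for preferring the chosen plan:
- Oxidative addition and transmetalation must both occur at a carbon with two ortho oxygens, and the partner is itself branched at the reacting carbon.
- Alpha-metalated butenolides are prone to protodemetalation.
- A1 needs a halogenation that selects C8 over C6 and C3.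
- A2 needs its own halogenation, elimination and stannylation sequence, so the total count is clearly higher than five.

**Alternative 2:** The cut is C2'–C3' and O1'–C5', with CO as the C1 unit. The forward key step is palladium-catalysed cyclocarbonylation (Pd(dba)2, 1,4-bis(diphenylphosphino)butane, CO/H2) of 8-(3-hydroxy-3-methylbut-1-yn-1-yl)-7-methoxy-2-phenyl-4H-chromen-4-one A3 through an allenylpalladium species. Grounds for preferring the chosen plan:
- The ring-forming step is attractive, but the hindered C8–C bond is still made by a cross-coupling on A1. The plan inherits the site-selective halogenation, and its key step does not address that bond.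
- Palladium would have to sit on C3' next to the di-ortho-substituted ring and insert CO there.
- Pressurised CO/H2 is needed.
- Counted from the same acetophenone, the sequence is no shorter.
- The chosen plan reaches the same allenoic acid oxidation level with no metal at C8.

**Alternative 3:** The cut is C3'=C4' and C2'–O1'. The forward key step is an intramolecular Knoevenagel-type aldol condensation of 2-methyl-1-oxopropan-2-yl (7-methoxy-4-oxo-2-phenyl-4H-chromen-8-yl)acetate A6. A6 would be made from (7-methoxy-4-oxo-2-phenyl-4H-chromen-8-yl)acetic acid A4 and 2-hydroxy-2-methylpropanal A5. Grounds for preferring the chosen plan: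
- A4 requires a two-carbon homologation at C8 (allyl ether, Claisen shift, oxidative cleavage, oxidation).
- The acylation of the tertiary, self-condensing A5 is hindered.
- The base needed for the condensation threatens ring C.
- The route is several steps longer and forms ring D one bond at a time.

Key step: step 3

## Steps

Step 1
Reactants: 1 paeonol, 1-(2-hydroxy-4-methoxyphenyl)ethan-1-one; 2 3-chloro-3-methylbut-1-yne
Product: 3 1-{4-methoxy-2-[(2-methylbut-3-yn-2-yl)oxy]phenyl}ethan-1-one
Conditions: CuCl2·2H2O (1 mol %), DBU (1.3 equiv), MeCN, 0 °C to rt
Reagents that add atoms: none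
Why: Copper-catalysed propargylic etherification of a phenol: monovalent copper formed in situ gives the acetylide of 2, which loses chloride to a copper allenylidene, and the phenoxide of 1 adds to its tertiary gamma-carbon, so the tertiary C–O bond forms where direct substitution cannot. Full deprotonation by DBU breaks the hydrogen bond to the acetyl group, and the low temperature keeps 3 from rearranging.

Step 2
Reactants: 3 1-{4-methoxy-2-[(2-methylbut-3-yn-2-yl)oxy]phenyl}ethan-1-one; 4 carbon dioxide
Product: 5 4-(2-acetyl-5-methoxyphenoxy)-4-methylpent-2-ynoic acid
Conditions: AgI (2 mol %), Cs2CO3 (1.5 equiv), CO2 (1–2 atm), DMF, 50 °C; then 1 M HCl, 0 °C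
Reagents that add atoms: none
Why: Silver-catalysed carboxylation of a terminal alkyne: pi-activation by monovalent silver lets carbonate form the silver acetylide, which adds to 4, so no strong base meets the more acidic acetyl group. C5' is quaternary, so base cannot isomerise the alkyne, and any reversible carboxylation at the ketone is undone on acidification.

Step 3
Reactants: 5 4-(2-acetyl-5-methoxyphenoxy)-4-methylpent-2-ynoic acid
Product: 8 3-(3-acetyl-2-hydroxy-6-methoxyphenyl)-5,5-dimethylfuran-2(5H)-one, via allenoic acid 6 (not isolated), via chromene acid 7 (not isolated)
Conditions: o-dichlorobenzene (0.05 M), 160 °C, Ar; then MsOH (20 mol %), 100 °C, same flask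
Reagents that add atoms: none
Why: Proposed new method: the elementary steps are known reaction types (aromatic propargyl Claisen rearrangement of aryl 1,1-dimethylpropargyl ethers to 2,2-dimethylchromenes; cycloisomerisation of 2,3-allenoic acids to butenolides), but their union with transfer of C5' from the phenol oxygen to the carboxyl oxygen has not been shown on this substrate class. Heating triggers the [3,3] shift in which the slender sp carbon C3' bonds to the only unsubstituted ortho carbon (future C8) while the O–C5' bond breaks, and enolisation of the dienone gives 6; attack at the acetyl-bearing ortho carbon cannot rearomatise and reverts, so the substrate itself secures the site selectivity. 6 has two exits: protonation of the central allene carbon C4' and capture of the tertiary allyl cation at C5' by the carboxyl oxygen gives 8 directly (formally 5-endo-trig, the mode of all allenoic acid lactonisations), or a [1,5]-hydrogen shift from the phenol followed by oxa-6-pi electrocyclisation gives the pyran 7, and the first exit is favoured here because the phenol O–H is held in a hydrogen bond to the acetyl oxygen and must leave it to reach C4'. MsOH then joins both exits: proton relay from the acetyl oxygen to the pyran oxygen ionises the tertiary allylic O–C5' bond of 7 to the same allyl cation, whose charge is shared with the 2-hydroxy-6-methoxyaryl ring, so the C3'–C4' bond can rotate and bring C5' to the carboxyl group. The selectivity needed, lactone over pyran, is thermodynamic: 8 gains the chelated phenol–acetyl hydrogen bond and loses the peri clash between the C4 carboxyl and the C5 methoxy group of 7, which should outweigh the strain of the five-membered lactone. The carboxyl group on the alkyne destabilises the propargyl cation, so ether heterolysis should not outrun the pericyclic step, and base is excluded so that the phenol oxygen does not add to C4' of 6. No stereocentre is formed.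

Step 4
Reactants: 8 3-(3-acetyl-2-hydroxy-6-methoxyphenyl)-5,5-dimethylfuran-2(5H)-one; 9 benzaldehyde
Product: 10 3-{2-hydroxy-6-methoxy-3-[(E)-3-phenylprop-2-enoyl]phenyl}-5,5-dimethylfuran-2(5H)-one
Conditions: KOH (3 equiv), EtOH, rt; then 1 M HCl to pH 1
Reagents that add atoms: none
Why: Claisen–Schmidt condensation: the acetyl methyl group is the only enolisable position (C5' quaternary, C4'–H vinylic), and E1cB loss of water gives the E enone. Any lactone opened by hydroxide keeps its Z geometry and its gem-dimethyl carbinol and should close again on acidification.

Step 5
Reactants: 10 3-{2-hydroxy-6-methoxy-3-[(E)-3-phenylprop-2-enoyl]phenyl}-5,5-dimethylfuran-2(5H)-one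
Product: 11 8-(5,5-dimethyl-2-oxo-2,5-dihydrofuran-3-yl)-7-methoxy-2-phenyl-4H-chromen-4-one (target)
Conditions: I2 (10 mol %), DMSO, 130 °C
Reagents that add atoms: none
Why: Iodine-catalysed oxidative cyclisation of a 2'-hydroxychalcone: 6-endo-trig oxa-Michael closure forms O1–C2, iodination at C3 and loss of HI install the C2=C3 bond, and DMSO reoxidises HI. Ring D has no enolisable or readily oxidised C–H, and the catalytic iodine load limits ring iodination.

## Compound list

1 | paeonol, 1-(2-hydroxy-4-methoxyphenyl)ethan-1-one | CC(=O)c1ccc(OC)cc1O | starting material
2 | 3-chloro-3-methylbut-1-yne | CC(C)(Cl)C#C | starting material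
3 | 1-{4-methoxy-2-[(2-methylbut-3-yn-2-yl)oxy]phenyl}ethan-1-one | CC(=O)c1ccc(OC)cc1OC(C)(C)C#C | intermediate
4 | carbon dioxide | O=C=O | starting material
5 | 4-(2-acetyl-5-methoxyphenoxy)-4-methylpent-2-ynoic acid | CC(=O)c1ccc(OC)cc1OC(C)(C)C#CC(=O)O | intermediate
6 | 2-(3-acetyl-2-hydroxy-6-methoxyphenyl)-4-methylpenta-2,3-dienoic acid (not isolated) | CC(=O)c1ccc(OC)c(C(C(=O)O)=C=C(C)C)c1O | intermediate
7 | 8-acetyl-5-methoxy-2,2-dimethyl-2H-chromene-4-carboxylic acid (not isolated) | CC(=O)c1ccc(OC)c2c1OC(C)(C)C=C2C(=O)O | intermediate
8 | 3-(3-acetyl-2-hydroxy-6-methoxyphenyl)-5,5-dimethylfuran-2(5H)-one | CC(=O)c1ccc(OC)c(C2=CC(C)(C)OC2=O)c1O | intermediate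
9 | benzaldehyde | O=Cc1ccccc1 | starting material
10 | 3-{2-hydroxy-6-methoxy-3-[(E)-3-phenylprop-2-enoyl]phenyl}-5,5-dimethylfuran-2(5H)-one | COc1ccc(C(=O)/C=C/c2ccccc2)c(O)c1C1=CC(C)(C)OC1=O | intermediate
11 | 8-(5,5-dimethyl-2-oxo-2,5-dihydrofuran-3-yl)-7-methoxy-2-phenyl-4H-chromen-4-one | COc1ccc2c(=O)cc(-c3ccccc3)oc2c1C1=CC(C)(C)OC1=O | target

## Step count and risks

Total step count: 5. Longest linear sequence: 5 (1 to 11).

**Step 3 (key step, bears the label).**
- Three processes are most likely to interfere. The alkynoic acid may lose CO2 at the temperature of the [3,3] shift. The transfer of C5' from the phenol oxygen to the carboxyl oxygen may stay incomplete, either because ionisation of the pyran C–O bond is slower than acid-induced oligomerisation or because the equilibrium is less one-sided than argued. The phenol oxygen may add to the central allene carbon.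
- The fallback uses known chemistry, sets out from 5 and returns at 8. It trades the redox-neutral isomerisation for a reduce-then-oxidise detour in which the hydrogen shift to a pyran is impossible.
- Semi-hydrogenation of 5 (H2, Pd on CaCO3 poisoned with Pb(OAc)2, quinoline, EtOAc) should give (Z)-4-(2-acetyl-5-methoxyphenoxy)-4-methylpent-2-enoic acid F1.
- The aromatic Claisen rearrangement of this 1,1-dimethylallyl aryl ether is run in a non-polar medium that disfavours ether ionisation (toluene, 110 °C). It should give racemic 2-(3-acetyl-2-hydroxy-6-methoxyphenyl)-4-methylpent-3-enoic acid F2.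
- Phenylselenolactonisation (PhSeCl, CH2Cl2, −78 °C) has the carboxyl oxygen attacking the tertiary carbon while the chelated phenol stays idle. It should give racemic trans-(3S*,4R*)-3-(3-acetyl-2-hydroxy-6-methoxyphenyl)-5,5-dimethyl-4-(phenylselanyl)oxolan-2-one F3.
- Oxidation (H2O2, pyridine, CH2Cl2, 0 °C) and syn elimination of the selenoxide toward the cis C3'–H should return 8.

**Step 1.**
- The O-alkylation may be sluggish because the phenol is hydrogen-bonded to and flanked by the acetyl group, so dehydrochlorination of 2 may consume the electrophile first.
- The fallback sets out from 2 and returns at 3, and it installs the acetyl group after the ether bond.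
- 2 is joined under the same copper catalysis to commercial, unchelated 2-bromo-5-methoxyphenol to give 1-bromo-4-methoxy-2-[(2-methylbut-3-yn-2-yl)oxy]benzene F4.
- Stille coupling with tributyl(1-ethoxyvinyl)stannane (Pd(PPh3)4, toluene, 90 °C) should give 1-(1-ethoxyethenyl)-4-methoxy-2-[(2-methylbut-3-yn-2-yl)oxy]benzene F5.
- Mild hydrolysis (1 M HCl, THF, rt) should give 3.

**Step 2.**
- The carboxylation is reversible and may fall back during work-up, and warm carbonate in DMF may start aldol self-condensation at the acetyl group.
- The fallback sets out from 3 and returns at 5, and it changes the C1 source and the polarity.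
- Oxidative methoxycarbonylation with CO under nearly neutral conditions (PdCl2 cat., CuCl2, NaOAc, CO 1 atm, MeOH, rt) should give methyl 4-(2-acetyl-5-methoxyphenoxy)-4-methylpent-2-ynoate F6.
- Saponification (LiOH, THF/H2O, 0 °C) should give 5.

**Step 4.**
- Hydroxide may attack ring D, with lactone opening and slow or incomplete reclosure, or with conjugate addition at C4'. The condensation may also stall at the aldol stage.
- The fallback sets out from 8 and returns at 11, and it bypasses 10 and step 5 by acyl transfer in place of aldol and oxidation (Baker–Venkataraman route).
- Benzoylation (BzCl, pyridine, DMAP) should give 6-acetyl-2-(5,5-dimethyl-2-oxo-2,5-dihydrofuran-3-yl)-3-methoxyphenyl benzoate F7.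
- Base-induced O-to-C benzoyl shift (KOH, pyridine, 50 °C) should give 1-[3-(5,5-dimethyl-2-oxo-2,5-dihydrofuran-3-yl)-2-hydroxy-4-methoxyphenyl]-3-phenylpropane-1,3-dione F8.
- Cyclodehydration (H2SO4 cat., AcOH, 90 °C) should give 11.

## Further compounds

F1 | step 3 | (Z)-4-(2-acetyl-5-methoxyphenoxy)-4-methylpent-2-enoic acid | CC(=O)c1ccc(OC)cc1OC(C)(C)/C=C\C(=O)O
F2 | step 3 | 2-(3-acetyl-2-hydroxy-6-methoxyphenyl)-4-methylpent-3-enoic acid (racemic) | CC(=O)c1ccc(OC)c(C(C=C(C)C)C(=O)O)c1O
F3 | step 3 | trans-(3S*,4R*)-3-(3-acetyl-2-hydroxy-6-methoxyphenyl)-5,5-dimethyl-4-(phenylselanyl)oxolan-2-one (racemic, one enantiomer drawn) | O=C1OC(C)(C)[C@H]([Se]c2ccccc2)[C@H]1c1c(O)c(C(C)=O)ccc1OC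
F4 | step 1 | 1-bromo-4-methoxy-2-[(2-methylbut-3-yn-2-yl)oxy]benzene | COc1ccc(Br)c(OC(C)(C)C#C)c1
F5 | step 1 | 1-(1-ethoxyethenyl)-4-methoxy-2-[(2-methylbut-3-yn-2-yl)oxy]benzene | C=C(OCC)c1ccc(OC)cc1OC(C)(C)C#C
F6 | step 2 | methyl 4-(2-acetyl-5-methoxyphenoxy)-4-methylpent-2-ynoate | CC(=O)c1ccc(OC)cc1OC(C)(C)C#CC(=O)OC
F7 | step 4 | 6-acetyl-2-(5,5-dimethyl-2-oxo-2,5-dihydrofuran-3-yl)-3-methoxyphenyl benzoate | CC(=O)c1ccc(OC)c(C2=CC(C)(C)OC2=O)c1OC(=O)c1ccccc1
F8 | step 4 | 1-[3-(5,5-dimethyl-2-oxo-2,5-dihydrofuran-3-yl)-2-hydroxy-4-methoxyphenyl]-3-phenylpropane-1,3-dione | O=C(CC(=O)c1ccccc1)c1ccc(OC)c(C2=CC(C)(C)OC2=O)c1O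
A1 | alternative 1 | 8-iodo-7-methoxy-2-phenyl-4H-chromen-4-one | COc1ccc2c(=O)cc(-c3ccccc3)oc2c1I
A2 | alternative 1 | 5,5-dimethyl-3-(tributylstannyl)furan-2(5H)-one | CCCC[Sn](CCCC)(CCCC)C1=CC(C)(C)OC1=O
A3 | alternative 2 | 8-(3-hydroxy-3-methylbut-1-yn-1-yl)-7-methoxy-2-phenyl-4H-chromen-4-one | COc1ccc2c(=O)cc(-c3ccccc3)oc2c1C#CC(C)(C)O
A4 | alternative 3 | (7-methoxy-4-oxo-2-phenyl-4H-chromen-8-yl)acetic acid | COc1ccc2c(=O)cc(-c3ccccc3)oc2c1CC(=O)O
A5 | alternative 3 | 2-hydroxy-2-methylpropanal | CC(C)(O)C=O
A6 | alternative 3 | 2-methyl-1-oxopropan-2-yl (7-methoxy-4-oxo-2-phenyl-4H-chromen-8-yl)acetate | COc1ccc2c(=O)cc(-c3ccccc3)oc2c1CC(=O)OC(C)(C)C=O
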